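## The problem

The target 15 is an open-chain 1,7-diarylheptanoid whose chain is numbered here from C1 (on the catechol ring) to C7 (on the 4-hydroxyphenyl ring), and since no ring has to be closed the work lies in joining two arene-bearing fragments and placing the oxygen and the alkene on the chain. The single stereocentre, C3, carries the acetate and is (S). Its two carbon arms, C2–C1 and C4–C5, are both CH2CH2 units and differ only one atom further out (aryl ipso carbon against the C6 alkene carbon), so no second stereocentre can relay control and a reagent that must tell the arms apart, as in reduction of a C3 ketone, has almost nothing to hold on to. The C6=C7 alkene is E and conjugated to a 4-oxygenated arene, and such a styrene is easily protonated and accepts metal hydrides and radicals, which limits what may be done while it is present. The catechol oxidises readily in base and air, and the secondary acetate must survive beside three phenols, which rules out hydrolytic, hydrogenolytic and strongly Lewis-acidic deprotection at the end. The feature that opens a direct solution is that C3 is the carbinol carbon of an ester next to an unfunctionalised C4 methylene. A C3 radical bearing the acetoxy group is planar and oxygen-stabilised, and it is reachable from an aldehyde and acetyl bromide. On a chiral nickel centre its two faces differ by acetoxy against alkyl, a large difference, and not by one arm against the other.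

## Retrosynthesis

**15 ⇒ 14.** The last operation should only free the three phenols, so the first cut is at the three aryl O–Si bonds, leading to the tris(tert-butyldimethylsilyl) ether 14. Methyl ethers would need boron tribromide, benzyl ethers would need a hydrogenolysis that also saturates C6=C7, and phenol acetates could not be told reliably from the C3 acetate. Aryl silyl ethers fall to buffered fluoride, which leaves a secondary acetate and a styrene alone. Compound 14 is no simpler in skeleton, but it is non-polar, not air-sensitive and already holds the whole chain, the stereocentre and the alkene. The forward step must stay near neutral.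

**14 ⇒ 12 (through 13).** The C6=C7 π-bond is traced back to a C7–O bond and a C6–H bond, that is, to the C7 triethylsilyl ether 12, which passes through the free carbinol 13.
- The key reaction requires this: its olefin partner may hold only one reactive π-bond, and a styrene or 1,3-diene spanning C4–C7 would take up nickel hydride at the benzylic or allylic carbon.
- Carrying the alkene as its hydrate costs nothing, because allyl-metal addition to an aryl aldehyde gives exactly this pattern.
- The C7 configuration is irrelevant, since both epimers collapse to one E-alkene.
- The elimination is placed before phenol release, so that the C7 cation arises in a molecule without free, nucleophilic phenols.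
- The forward reaction must distinguish the alkyl silyl ether at C7 (triethylsilyl, acid-labile) from the aryl silyl ethers and eliminate towards C6 with E geometry.
- Compound 14 has C3 as its only stereocentre and is therefore the convenient point to assay enantiomeric purity.

**12 ⇒ 6 + 11.** The central cut is the C3–C4 bond, giving the racemic 1-bromoalkyl acetate 6 (C1–C3) and the terminal olefin 11 (C4–C7).
- A cut at C2–C3 or C4–C5 would leave C3 as a carbonyl or organometallic carbon that must later be turned into a stereodefined carbinol between two like arms.
- The C3–C4 cut forms the stereocentre in the bond-forming event, from racemic material, with the acetate already attached.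
- Both fragments are achiral or racemic, of similar size, and a few steps from commodity chemicals.
- The forward reaction must be an enantioconvergent alkyl–alkyl coupling in which the nucleophilic partner is generated from the olefin and a hydrosilane.

**6 ⇒ 4 + 5, and 4 ⇒ 3 ⇒ 2 ⇒ 1.** The C3–Br and C3–O(acyl) bonds of 6 are removed together by taking acetyl bromide 5 off the aldehyde 4. This addition is the standard entry to 1-haloalkyl esters and makes the electrophile in one operation. Aldehyde 4 comes from the methyl ester 3 by partial reduction, 3 from the catechol ester 2 by silylation, and 2 from dihydrocaffeic acid 1 by esterification. The bromide must be formed without strong Lewis acid so that the aryl silyl ethers survive.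

**11 ⇒ 10 ⇒ 8 + 9, and 8 ⇒ 7.** The C7–O silyl bond of 11 is cut to the homoallylic alcohol 10, and the C6–C7 bond of 10 to 4-(tert-butyldimethylsilyloxy)benzaldehyde 8 and allylmagnesium bromide 9. Aldehyde 8 is the silyl ether of 4-hydroxybenzaldehyde 7. A Grignard addition suffices because C7 need not be controlled.

## Roads not taken

**Alternative 1:** The cut is at the C3–O bond, with C3 to C7 supplied by a five-membered ring.
- Forward step: (S)-2-{2-[3,4-bis(tert-butyldimethylsilyloxy)phenyl]ethyl}cyclopentanone A1 is treated with a buffered peracid. The more substituted α-carbon migrates with retention and gives the six-membered lactone A2.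
- Merits: the oxygen insertion is stereospecific, so once A1 is in hand the course at C3 is more certain than in any catalyst-controlled step, the chosen one included. The lactone carbonyl (C7) is ready for attachment of the aryl ring.
- Weak points: the stereocentre of A1 is α to a ketone and enolisable. It would be made by a stoichiometric auxiliary alkylation and must survive auxiliary removal and the acidic by-product of the oxidation. After A2 the sequence still needs mono-addition of an aryl-metal reagent to the lactone, acetylation, ketone reduction and dehydration at C7.
- Comparison: the end-game holds the same late benzylic dehydration as the chosen plan, reached over several more steps. Against the greater stereochemical certainty of this road, the chosen plan sets a catalytic construction of C3 from racemic material, the acetate delivered in the same step, and a shorter sequence.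

**Alternative 2:** The cut is at C4–C5.
- Forward step: racemic 1-[4-(tert-butyldimethylsilyloxy)phenyl]prop-2-en-1-ol A3 and triethyl orthoacetate A4 form a ketene acetal, which rearranges through a chair (Johnson–Claisen) to the E-pentenoate A5.
- Merits: the E-styrene is fixed early by the transition-state geometry, without acid and without a dehydration. On the alkene problem this road is better than the chosen plan.
- Weak points: C3 is left as an ester carbon, so the stereocentre is untouched. The natural continuation is the ketone A6, whose enantioselective reduction must tell a 2-arylethyl arm from a 4-arylbut-3-enyl arm. Chemical catalysts are poorly suited to that, and a resolution would halve the material.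
- Comparison: the chosen plan accepts a late, epimer-convergent dehydration and in return solves C3 directly, which is the harder of the two problems.

**Alternative 3:** The cut is at C2–C3.
- Forward step: the triisopropylbenzoate A7 is deprotonated at C3 by an alkyllithium base bound to a sparteine-type diamine. The configurationally stable lithium compound is trapped by the boronic ester A8, and 1,2-migration in the ate complex gives the secondary boronate A9. Oxidation with retention and acetylation follow.
- Merits: stereocontrol rests on the reagent, is indifferent to the likeness of the two arms, and is probably more predictable in level than a catalytic coupling on an untested substrate. The E-alkene is already in place.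
- Weak points: A7 holds a styrene with allylic C5 hydrogens, so carbolithiation and allylic deprotonation compete with α-oxygen lithiation, and aryl silyl ethers are exposed to a strong base. A stoichiometric chiral diamine and cryogenic conditions are required. The basic peroxide oxidation has to spare three aryl silyl ethers, the acetate comes only in a further step, and both partners need longer preparations than 6 and 11.
- Comparison: against the better predictability of this road, the chosen plan sets catalytic stereocontrol under near-neutral conditions, no organolithium beside a styrene, and direct delivery of the ester.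

Key step: step 8

Assumption: the sense of induction at C3 follows the antipode of the bis(oxazoline) ligand, both antipodes are accessible, and the one that leads to the (S)-acetate is used in step 8; the configuration at C3 should be verified on compound 14.

## Steps

Step 1
Reactants: 1 3-(3,4-dihydroxyphenyl)propanoic acid (dihydrocaffeic acid)
Product: 2 methyl 3-(3,4-dihydroxyphenyl)propanoate
Conditions: MeOH, H2SO4 (cat.), reflux
Reagents that add atoms: methanol, CO
Why: Fischer esterification; the catechol is inert to acidic methanol, and the methyl ester can later be stopped at the aldehyde oxidation level.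

Step 2
Reactants: 2 methyl 3-(3,4-dihydroxyphenyl)propanoate
Product: 3 methyl 3-[3,4-bis(tert-butyldimethylsilyloxy)phenyl]propanoate
Conditions: TBSCl (2.5 equiv), imidazole, DMF, rt
Reagents that add atoms: tert-butyldimethylsilyl chloride, CC(C)(C)[Si](C)(C)Cl
Why: Imidazole-promoted silylation of both phenols; aryl tert-butyldimethylsilyl ethers tolerate hydride reduction and mild acid and are later removed by fluoride without loss of an acetate.

Step 3
Reactants: 3 methyl 3-[3,4-bis(tert-butyldimethylsilyloxy)phenyl]propanoate
Product: 4 3-[3,4-bis(tert-butyldimethylsilyloxy)phenyl]propanal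
Conditions: i-Bu2AlH (1.1 equiv), CH2Cl2, −78 °C; aq. potassium sodium tartrate
Reagents that add atoms: none
Why: Partial reduction of an ester with diisobutylaluminium hydride; the tetrahedral aluminium hemiacetal persists at −78 °C and releases the aldehyde only on work-up.

Step 4
Reactants: 4 3-[3,4-bis(tert-butyldimethylsilyloxy)phenyl]propanal; 5 acetyl bromide
Product: 6 1-bromo-3-[3,4-bis(tert-butyldimethylsilyloxy)phenyl]propyl acetate (racemic)
Conditions: AcBr (1.05 equiv), CH2Cl2, −20 °C → rt; volatiles removed, used crude
Reagents that add atoms: none
Why: Addition of an acyl bromide across an aldehyde carbonyl (1-haloalkyl ester formation) through O-acylation and collapse of the acyloxycarbenium bromide ion pair; no Lewis acid is added so that the aryl silyl ethers are spared, and the moisture-sensitive racemate is used at once.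

Step 5
Reactants: 7 4-hydroxybenzaldehyde
Product: 8 4-(tert-butyldimethylsilyloxy)benzaldehyde
Conditions: TBSCl (1.2 equiv), imidazole, DMF, rt
Reagents that add atoms: tert-butyldimethylsilyl chloride, CC(C)(C)[Si](C)(C)Cl
Why: Imidazole-promoted phenol silylation; it removes the acidic proton before the Grignard step and gives the same phenol protection as in fragment 6.

Step 6
Reactants: 8 4-(tert-butyldimethylsilyloxy)benzaldehyde; 9 allylmagnesium bromide
Product: 10 1-[4-(tert-butyldimethylsilyloxy)phenyl]but-3-en-1-ol (racemic)
Conditions: THF, −78 °C → 0 °C; aqueous work-up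
Reagents that add atoms: none
Why: Grignard 1,2-addition of an allyl-metal to an aryl aldehyde forms C6–C7; the C7 centre is left racemic on purpose because it is erased in step 9.

Step 7
Reactants: 10 1-[4-(tert-butyldimethylsilyloxy)phenyl]but-3-en-1-ol (racemic)
Product: 11 tert-butyldimethyl{4-[1-(triethylsilyloxy)but-3-en-1-yl]phenoxy}silane (racemic)
Conditions: TESCl (1.2 equiv), imidazole, CH2Cl2, 0 °C → rt
Reagents that add atoms: triethylsilyl chloride, CC[Si](Cl)(CC)CC
Why: Silylation of a secondary alcohol; the alkyl triethylsilyl ether is far more acid-labile than the aryl tert-butyldimethylsilyl ethers, which allows C7 to be addressed alone in step 9.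

Step 8
Reactants: 6 1-bromo-3-[3,4-bis(tert-butyldimethylsilyloxy)phenyl]propyl acetate (racemic); 11 tert-butyldimethyl{4-[1-(triethylsilyloxy)but-3-en-1-yl]phenoxy}silane (racemic)
Product: 12 (3S)-1-[3,4-bis(tert-butyldimethylsilyloxy)phenyl]-7-[4-(tert-butyldimethylsilyloxy)phenyl]-7-(triethylsilyloxy)heptan-3-yl acetate (mixture of C7 epimers)
Conditions: NiBr2·diglyme (10 mol%), chiral isopropylidene-bridged bis(oxazoline) ligand (12 mol%, antipode giving 3S), (EtO)3SiH (2 equiv), K3PO4·H2O (2 equiv), DMA, 0 °C → rt
Reagents that add atoms: none
Why: This is the nickel-hydride enantioconvergent hydroalkylation of a terminal olefin with a racemic 1-bromoalkyl ester, a known reaction type for this electrophile class. Silane and phosphate convert the nickel bromide–ligand complex into a nickel hydride, which inserts the monosubstituted C4=C5 bond of 11 with hydride going to C5 and nickel to the terminal C4. Monovalent nickel abstracts bromine from 6 and gives the planar, oxygen-stabilised C3 radical, which erases the configuration of the racemate. The chiral primary-alkyl nickel complex captures this radical, and reductive elimination from trivalent nickel forms the C3–C4 bond; no ring is closed. The C3 stereocentre is under catalyst control alone: the ligand pocket, aided by coordination of the acetate carbonyl, distinguishes acetoxy from the alkyl chain, so the likeness of the two CH2CH2 arms does not matter. The step needs anti-Markovnikov insertion and reaction at a single π-bond, and both are secured because 11 holds one unconjugated terminal alkene, with C7 kept sp3 so that no styrene or diene competes and no oxygen sits β to nickel. The racemic C7 centre is a spectator and gives two epimers that converge in step 9.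

Step 9
Reactants: 12 (3S)-1-[3,4-bis(tert-butyldimethylsilyloxy)phenyl]-7-[4-(tert-butyldimethylsilyloxy)phenyl]-7-(triethylsilyloxy)heptan-3-yl acetate (mixture of C7 epimers)
Product: 14 (3S,6E)-1-[3,4-bis(tert-butyldimethylsilyloxy)phenyl]-7-[4-(tert-butyldimethylsilyloxy)phenyl]hept-6-en-3-yl acetate, via C7 benzylic alcohol 13 (not isolated)
Conditions: TsOH·H2O (0.1 equiv), toluene (0.02 M), rt → 60 °C
Reagents that add atoms: none
Why: Acid cleavage of the labile triethylsilyl ether followed by E1 dehydration of the 1-arylalkanol, the standard route to β-alkylstyrenes; the 4-silyloxyphenyl group stabilises the C7 cation and loss of a C6 proton gives the conjugated alkene, E under thermodynamic control, from both C7 epimers. Aryl silyl ethers and the secondary acetate are stable to catalytic sulfonic acid in toluene, and C3 cannot ionise.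

Step 10
Reactants: 14 (3S,6E)-1-[3,4-bis(tert-butyldimethylsilyloxy)phenyl]-7-[4-(tert-butyldimethylsilyloxy)phenyl]hept-6-en-3-yl acetate
Product: 15 (3S,6E)-1-(3,4-dihydroxyphenyl)-7-(4-hydroxyphenyl)hept-6-en-3-yl acetate
Conditions: n-Bu4NF (3.5 equiv), AcOH (4 equiv), THF, 0 °C, argon
Reagents that add atoms: none
Why: Fluoride-mediated cleavage of the three aryl silyl ethers; acetic acid keeps the medium near neutral, so the secondary acetate is not hydrolysed, the catechol is not exposed to base and air, and C3 and the E-alkene are untouched.

## Compound list

1 | 3-(3,4-dihydroxyphenyl)propanoic acid (dihydrocaffeic acid) | OC(=O)CCc1ccc(O)c(O)c1 | starting material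
2 | methyl 3-(3,4-dihydroxyphenyl)propanoate | COC(=O)CCc1ccc(O)c(O)c1 | intermediate
3 | methyl 3-[3,4-bis(tert-butyldimethylsilyloxy)phenyl]propanoate | COC(=O)CCc1ccc(O[Si](C)(C)C(C)(C)C)c(O[Si](C)(C)C(C)(C)C)c1 | intermediate
4 | 3-[3,4-bis(tert-butyldimethylsilyloxy)phenyl]propanal | O=CCCc1ccc(O[Si](C)(C)C(C)(C)C)c(O[Si](C)(C)C(C)(C)C)c1 | intermediate
5 | acetyl bromide | CC(=O)Br | starting material
6 | 1-bromo-3-[3,4-bis(tert-butyldimethylsilyloxy)phenyl]propyl acetate (racemic) | CC(=O)OC(Br)CCc1ccc(O[Si](C)(C)C(C)(C)C)c(O[Si](C)(C)C(C)(C)C)c1 | intermediate
7 | 4-hydroxybenzaldehyde | O=Cc1ccc(O)cc1 | starting material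
8 | 4-(tert-butyldimethylsilyloxy)benzaldehyde | O=Cc1ccc(O[Si](C)(C)C(C)(C)C)cc1 | intermediate
9 | allylmagnesium bromide | C=CC[Mg]Br | starting material
10 | 1-[4-(tert-butyldimethylsilyloxy)phenyl]but-3-en-1-ol (racemic) | C=CCC(O)c1ccc(O[Si](C)(C)C(C)(C)C)cc1 | intermediate
11 | tert-butyldimethyl{4-[1-(triethylsilyloxy)but-3-en-1-yl]phenoxy}silane (racemic) | C=CCC(O[Si](CC)(CC)CC)c1ccc(O[Si](C)(C)C(C)(C)C)cc1 | intermediate
12 | (3S)-1-[3,4-bis(tert-butyldimethylsilyloxy)phenyl]-7-[4-(tert-butyldimethylsilyloxy)phenyl]-7-(triethylsilyloxy)heptan-3-yl acetate (mixture of C7 epimers) | CC(=O)O[C@@H](CCCC(O[Si](CC)(CC)CC)c1ccc(O[Si](C)(C)C(C)(C)C)cc1)CCc1ccc(O[Si](C)(C)C(C)(C)C)c(O[Si](C)(C)C(C)(C)C)c1 | intermediate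
13 | (3S)-1-[3,4-bis(tert-butyldimethylsilyloxy)phenyl]-7-[4-(tert-butyldimethylsilyloxy)phenyl]-7-hydroxyheptan-3-yl acetate (mixture of C7 epimers, not isolated) | CC(=O)O[C@@H](CCCC(O)c1ccc(O[Si](C)(C)C(C)(C)C)cc1)CCc1ccc(O[Si](C)(C)C(C)(C)C)c(O[Si](C)(C)C(C)(C)C)c1 | intermediate
14 | (3S,6E)-1-[3,4-bis(tert-butyldimethylsilyloxy)phenyl]-7-[4-(tert-butyldimethylsilyloxy)phenyl]hept-6-en-3-yl acetate | CC(=O)O[C@@H](CC/C=C/c1ccc(O[Si](C)(C)C(C)(C)C)cc1)CCc1ccc(O[Si](C)(C)C(C)(C)C)c(O[Si](C)(C)C(C)(C)C)c1 | intermediate
15 | (3S,6E)-1-(3,4-dihydroxyphenyl)-7-(4-hydroxyphenyl)hept-6-en-3-yl acetate | CC(=O)O[C@@H](CC/C=C/c1ccc(O)cc1)CCc1ccc(O)c(O)c1 | target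

## Step count and risks

Total step count: 10. Longest linear sequence: 7 (steps 1, 2, 3, 4, 8, 9, 10).

**Step 8 (key step).**
- What may go wrong: loss of the electrophile before coupling. 1-Bromoalkyl esters revert hydrolytically to aldehyde and are simply reduced at the C–Br bond, and the medium holds hydrated phosphate and a hydride source.
- Further risks: enantioselection on this particular pair may fall short, the phosphate base may partly strip aryl silyl groups, and nickel hydride may isomerise the terminal olefin.
- Fallback: leave nickel chemistry and set C3 by hydrolytic kinetic resolution, setting out from aldehyde 4 and coming back at 14.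
  - Trimethylsulfonium iodide and n-BuLi (THF, 0 °C) convert 4 into the racemic epoxide 2-{2-[3,4-bis(tert-butyldimethylsilyloxy)phenyl]ethyl}oxirane F1.
  - The chiral (salen)Co(OAc) complex (salen = N,N′-bis(3,5-di-tert-butylsalicylidene)-trans-cyclohexane-1,2-diamine dianion) and 0.55 equiv of water consume the (S)-epoxide and leave the (R)-epoxide F2.
  - Allylmagnesium bromide 9 with catalytic CuI opens F2 at the terminal carbon and gives (3S)-1-[3,4-bis(tert-butyldimethylsilyloxy)phenyl]hept-6-en-3-ol F3.
  - Ac2O, pyridine and catalytic DMAP give the acetate F4.
  - Cross-metathesis of F4 with tert-butyldimethyl(4-vinylphenoxy)silane F5 (from aldehyde 8 by Wittig methylenation with Ph3P=CH2), using the second-generation Grubbs catalyst in CH2Cl2 at 40 °C, should give the E-styrene 14.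
  - The price is half the material in the resolution and a longer sequence.

**Step 9.**
- What may go wrong: cationic oligomerisation of the electron-rich β-alkylstyrene as it forms, since the acid that ionises C7 can also protonate the product. Slow acyl transfer within the hydroxy acetate 13 and loss of aryl silyl groups on prolonged heating are lesser risks.
- Fallback: avoid the cation, setting out from 12 and coming back at 14.
  - HF·pyridine buffered with pyridine (THF, 0 °C) removes only the triethylsilyl group, and alcohol 13 is isolated.
  - The Burgess reagent (methyl N-(triethylammoniumsulfonyl)carbamate, toluene, 50 °C) converts 13 into the triethylammonium N-(methoxycarbonyl)sulfamate ester F6, which undergoes thermal syn-elimination to 14.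

**Step 4.**
- What may go wrong: incomplete or reversible addition of the acyl bromide to the enolisable aldehyde and reversion on concentration. The hydrogen bromide then set free promotes aldol-type self-condensation and attacks the aryl silyl ethers.
- Fallback: reach 6 by a different addition, setting out from 4 and coming back at 6.
  - Ac2O, Et3N and catalytic DMAP (60 °C) give the enol acetate 3-[3,4-bis(tert-butyldimethylsilyloxy)phenyl]prop-1-en-1-yl acetate F7 (E/Z mixture), which can be purified and stored.
  - One equivalent of anhydrous HBr in CH2Cl2 at −40 °C adds in the Markovnikov sense, the known route from enol esters to 1-bromoalkyl esters, so no excess acid remains.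

**Step 10.**
- What may go wrong: cleavage of the C3 acetate by hydroxide from wet fluoride, air oxidation of the catechol once phenoxide forms, and oligomerisation of the 4-hydroxystyrene during concentration.
- Fallback: never expose free phenoxide, setting out from 14 and coming back at 15.
  - CsF and Ac2O in DMF exchange each silyl group for acetyl as it is released and give the tetraacetate (3S,6E)-1-(3,4-diacetoxyphenyl)-7-(4-acetoxyphenyl)hept-6-en-3-yl acetate F8, a stable compound that can be purified.
  - NH4OAc in aqueous methanol at rt then removes the three aryl acetates, which are far more labile than the secondary alkyl acetate, and gives 15.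

## Further compounds

F1 | step 8 | 2-{2-[3,4-bis(tert-butyldimethylsilyloxy)phenyl]ethyl}oxirane (racemic) | C1OC1CCc2ccc(O[Si](C)(C)C(C)(C)C)c(O[Si](C)(C)C(C)(C)C)c2
F2 | step 8 | (R)-2-{2-[3,4-bis(tert-butyldimethylsilyloxy)phenyl]ethyl}oxirane | O1[C@@H](C1)CCc2ccc(O[Si](C)(C)C(C)(C)C)c(O[Si](C)(C)C(C)(C)C)c2
F3 | step 8 | (3S)-1-[3,4-bis(tert-butyldimethylsilyloxy)phenyl]hept-6-en-3-ol | O[C@@H](CCC=C)CCc1ccc(O[Si](C)(C)C(C)(C)C)c(O[Si](C)(C)C(C)(C)C)c1
F4 | step 8 | (3S)-1-[3,4-bis(tert-butyldimethylsilyloxy)phenyl]hept-6-en-3-yl acetate | CC(=O)O[C@@H](CCC=C)CCc1ccc(O[Si](C)(C)C(C)(C)C)c(O[Si](C)(C)C(C)(C)C)c1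
F5 | step 8 | tert-butyldimethyl(4-vinylphenoxy)silane | C=Cc1ccc(O[Si](C)(C)C(C)(C)C)cc1
F6 | step 9 | triethylammonium N-(methoxycarbonyl)sulfamate ester of alcohol 13 | COC(=O)[N-]S(=O)(=O)OC(CCC[C@H](OC(C)=O)CCc1ccc(O[Si](C)(C)C(C)(C)C)c(O[Si](C)(C)C(C)(C)C)c1)c1ccc(O[Si](C)(C)C(C)(C)C)cc1.CC[NH+](CC)CC
F7 | step 4 | 3-[3,4-bis(tert-butyldimethylsilyloxy)phenyl]prop-1-en-1-yl acetate (E/Z mixture) | CC(=O)OC=CCc1ccc(O[Si](C)(C)C(C)(C)C)c(O[Si](C)(C)C(C)(C)C)c1
F8 | step 10 | (3S,6E)-1-(3,4-diacetoxyphenyl)-7-(4-acetoxyphenyl)hept-6-en-3-yl acetate | CC(=O)O[C@@H](CC/C=C/c1ccc(OC(C)=O)cc1)CCc1ccc(OC(C)=O)c(OC(C)=O)c1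
A1 | alternative 1 | (S)-2-{2-[3,4-bis(tert-butyldimethylsilyloxy)phenyl]ethyl}cyclopentanone | O=C1[C@@H](CCC1)CCc1ccc(O[Si](C)(C)C(C)(C)C)c(O[Si](C)(C)C(C)(C)C)c1
A2 | alternative 1 | (S)-6-{2-[3,4-bis(tert-butyldimethylsilyloxy)phenyl]ethyl}oxan-2-one | O1[C@@H](CCCC1=O)CCc1ccc(O[Si](C)(C)C(C)(C)C)c(O[Si](C)(C)C(C)(C)C)c1
A3 | alternative 2 | 1-[4-(tert-butyldimethylsilyloxy)phenyl]prop-2-en-1-ol (racemic) | C=CC(O)c1ccc(O[Si](C)(C)C(C)(C)C)cc1
A4 | alternative 2 | triethyl orthoacetate | CCOC(C)(OCC)OCC
A5 | alternative 2 | ethyl (E)-5-[4-(tert-butyldimethylsilyloxy)phenyl]pent-4-enoate | CCOC(=O)CC/C=C/c1ccc(O[Si](C)(C)C(C)(C)C)cc1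
A6 | alternative 2 | (E)-1-[3,4-bis(tert-butyldimethylsilyloxy)phenyl]-7-[4-(tert-butyldimethylsilyloxy)phenyl]hept-6-en-3-one | O=C(CC/C=C/c1ccc(O[Si](C)(C)C(C)(C)C)cc1)CCc1ccc(O[Si](C)(C)C(C)(C)C)c(O[Si](C)(C)C(C)(C)C)c1
A7 | alternative 3 | (E)-5-[4-(tert-butyldimethylsilyloxy)phenyl]pent-4-en-1-yl 2,4,6-triisopropylbenzoate | CC(C)c1cc(C(C)C)c(C(=O)OCCC/C=C/c2ccc(O[Si](C)(C)C(C)(C)C)cc2)c(C(C)C)c1
A8 | alternative 3 | 2-{2-[3,4-bis(tert-butyldimethylsilyloxy)phenyl]ethyl}-4,4,5,5-tetramethyl-1,3,2-dioxaborolane | CC1(C)OB(CCc2ccc(O[Si](C)(C)C(C)(C)C)c(O[Si](C)(C)C(C)(C)C)c2)OC1(C)C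
A9 | alternative 3 | secondary pinacol boronate with boron at C3 in the spatial position of the target oxygen, (E)-alkene | CC1(C)OB([C@@H](CC/C=C/c2ccc(O[Si](C)(C)C(C)(C)C)cc2)CCc2ccc(O[Si](C)(C)C(C)(C)C)c(O[Si](C)(C)C(C)(C)C)c2)OC1(C)C
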